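All constants come from no measurement; the run is a simulation.

I begin with the constants. The concentration I fix first is that of J, because the gas refills it with a half-life of 0.0161 s, far shorter than the 2.3 s that J would last against G as charged. So I hold [J] at csat, the saturation concentration of X, 3.6 mM.

G 32 mM; X 3.6 mM (held); time 12 s

- amount of G.J and E together at 12 s, in percent of the G charged
- the change that raises the amount of G.J and E together at 12 s, in percent of the G charged most ("none" if none brings more than 2 percentage points) (south-west / south-east / north / south / none)
- amount of G.J and E together at 12 s, in percent of the G charged, after south-west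

- percentages count the G that a species holds: one G2 counts as two
- G.J is meant together with its E
- a doubled species enters its step squared and goes two at a time
- solid, in amounts per volume of the solution: E
- at the start none of J is dissolved
- run time (flask): 12 s

- south-west: doubling the dissolution coefficient of step 5, all else as stated
- south-east: doubling the transfer coefficient of step 1, all else as stated
- north: doubling the solubility in step 5, all else as stated
- south: doubling the saturation concentration of X, all else as stated

With [J] held, G + J → G.J is pseudo-first-order in G, with constant a = 9.5 M⁻¹ s⁻¹ × 3.6 mM = 0.0342 s⁻¹. The pairing 2 G → G2 removes G at a first rate constant b = 2 × 5.1 M⁻¹ s⁻¹ × 32 mM = 0.326 s⁻¹. I carry the crossing ratio ρ, the constant a over the constant b, 0.105. Integrating both losses, the fraction of charged G that has passed into G.J by time t is Y = ρ·ln(1 + (1 − e^(−at))/ρ), which gives Y = 15.1% at 12 s.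

Now I turn the settings by hand:

1. South: a and ρ both double, ρ going to 0.210, so Y goes to 27.3%, a gain of 12 percentage points.

2. South-east: a faster refill leaves a and ρ as they are, so I expect no gain.

3. North: J + G.J → J.G.J eats dissolved G.J. Held at the solubility 0.59 mM, it takes 0.44 points of the charge by 12 s, and doubling the solubility costs about that much again.

4. South-west: faster crystals trim that loss, so I expect a gain below 0.44 points.

I commit to y = 14.6%, with south as best.

The forecast gives y = 14.1%, yb = 14.3% and best = south, a y lower than mine, on the ground that “Doubling the saturation concentration therefore directly doubles the rate of the G.J step”.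

The simulation gives y = 14.2%, yb = 14.3% and best = south. The changes bring 11 points for south, 0.16 points for south-west, 0.056 points for south-east and −0.34 points for north; the crossing of X to J makes no difference here. The forecast stands. In this flask, y moves by 5 points with G at 14.9 mM or 73.0 mM, the time held, or with the reading at 5.02 s or 32.6 s, the amounts held; these are two routes by which the forecast's y could miss by that much.

    X ⇌ J, rate k1*(csat - [J]) (k1 = 43 s⁻¹, csat = 3.6 mM)
    G + J → G.J (k2 = 9.5 M⁻¹ s⁻¹)
    J + G.J → J.G.J (k3 = 5.5 M⁻¹ s⁻¹)
    2 G → G2 (k4 = 5.1 M⁻¹ s⁻¹)
    E ⇌ G.J, rate k5*(cs5 - [G.J]) while solid is left; crystals form when [G.J] > cs5 (cs5 = 0.59 mM, k5 = 0.65 s⁻¹)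

In this flask, Y = 15.1% stands beside G.J with E and J.G.J read together, 14.9%. The neighbouring flask is left until 30 s with its amounts held, so ρ stays 0.105 and Y becomes 20.6%. That run reads 18.9% for G.J with E and 1.59% for J.G.J, together 20.5%.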